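**Retrosynthetic overview**
1. Target 17 ⇐ ketal-triggered semipinacol: the allyl group shifts from C6 to C5 in the 6-allyl-6-hydroxy-5,5-dimethoxy carbinol 15. C6 becomes the ketone, one ketal methoxy stays as the C5 ether, and 6S is relayed to 5R.
2. 15 ⇐ catalyst-controlled allylation of the C6 ketone of quinone monoketal 14 ⇐ oxidative dearomatisation (PhI(OAc)2, MeOH) of the 5-methoxy-6-hydroxy dihydrobenzofuran 13.
3. Dihydrofuran ring (C2 and C3 set) ⇐ enantioselective quinone + propenylarene formal [3+2] of 10 and 7; a benzyl group on O6 keeps the two ring oxygens apart until O5 is methylated.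
4. 7 ⇐ p-cresol (bromination/oxidation, Cu methoxylation, Takai olefination); 10 ⇐ resorcinol (mono-benzylation, Teuber oxidation).
5. Ring order: the trimethoxyphenyl ring and the benzo ring are carried in, the dihydrofuran ring is closed in step 6, and the benzo ring is dearomatised last.

Reading of the target: (2S,3S,5R), with aryl and methyl trans on the dihydrofuran ring and the allyl group on the same face as the aryl group.
Assumption: the facial sense of catalyst-controlled step 6 is taken as delivered by the ligand antipode named; if a first run shows the opposite sense, the mirror-image ligand is used with no other change. In step 9 the enantiomer of the ligand is chosen so that the 6S carbinol is formed, as checked in a first run.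

**Step 1**
Reactants: 1 p-cresol
Product: 4 3,5-dibromo-4-hydroxybenzaldehyde, via 2,6-dibromo-4-methylphenol 2 (not isolated), via 2,6-dibromo-4-(dibromomethyl)phenol 3 (not isolated)
Conditions: Br2 (4.1 equiv), o-dichlorobenzene, 35 °C then 150 °C; then H2O, 100 °C
Reagents that add atoms: bromine, BrBr; water, O
Why: Electrophilic aromatic bromination at both positions ortho to the hydroxyl, then thermal radical benzylic dibromination and hydrolysis of the benzal bromide to the aldehyde (the established cresol-to-hydroxybenzaldehyde process); no stereocenter.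

**Step 2**
Reactants: 4 3,5-dibromo-4-hydroxybenzaldehyde
Product: 6 3,4,5-trimethoxybenzaldehyde, via sodium 4-formyl-2,6-dimethoxyphenoxide 5 (not isolated)
Conditions: NaOMe (4 equiv), CuCl (10 mol %), DMF/MeOH, 110 °C; then MeI (2 equiv), 40 °C
Reagents that add atoms: sodium methoxide, C[O-].[Na+]; iodomethane, CI
Why: CuCl-catalysed Ullmann-type methoxylation of both aryl bromides on the phenoxide, followed by Williamson O-methylation of the sodium phenoxide already present in the pot; no stereocenter.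

**Step 3**
Reactants: 6 3,4,5-trimethoxybenzaldehyde
Product: 7 (E)-1,2,3-trimethoxy-5-(prop-1-en-1-yl)benzene
Conditions: CH3CHI2 (2 equiv), CrCl2 (8 equiv), THF, rt
Reagents that add atoms: 1,1-diiodoethane, CC(I)I
Why: Takai–Utimoto olefination, in which the gem-dichromium reagent adds to the aldehyde and eliminates anti to give the E alkene (typically ≥ 95:5 for aryl aldehydes).

**Step 4**
Reactants: 8 resorcinol
Product: 9 3-(benzyloxy)phenol
Conditions: BnBr (1 equiv), 8 (3 equiv), K2CO3 (1 equiv), acetone, reflux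
Reagents that add atoms: benzyl bromide, BrCc1ccccc1
Why: Williamson etherification, with excess diol making the mono-ether the main product (unreacted resorcinol is washed out with water).

**Step 5**
Reactants: 9 3-(benzyloxy)phenol
Product: 10 2-(benzyloxy)cyclohexa-2,5-diene-1,4-dione
Conditions: (KSO3)2NO (2.2 equiv), KH2PO4, H2O/acetone, 0 °C → rt
Reagents that add atoms: potassium nitrosodisulfonate, [K+].[K+].[O-]S(=O)(=O)N([O])S(=O)(=O)[O-]
Why: Teuber oxidation of a para-unsubstituted phenol to the p-quinone, the alkoxy group directing oxygenation to the free para position.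

**Step 6**
Reactants: 7 (E)-1,2,3-trimethoxy-5-(prop-1-en-1-yl)benzene; 10 2-(benzyloxy)cyclohexa-2,5-diene-1,4-dione
Product: 11 (2S,3S)-6-(benzyloxy)-3-methyl-2-(3,4,5-trimethoxyphenyl)-2,3-dihydro-1-benzofuran-5-ol
Conditions: TiCl4/Ti(OiPr)4 (1:1), (R,R)-TADDOL (1.5 equiv of the chiral titanium TADDOLate), CH2Cl2, −78 → 0 °C
Reagents that add atoms: none
Why: Engler-type Lewis-acid-promoted quinone–propenylarene formal [3+2] cycloaddition (Michael addition then oxa-cyclisation): the C1 carbonyl and the benzyloxy oxygen chelate the chiral tetravalent titanium TADDOLate, the alkene β-carbon attacks C5 of the quinone on one enantioface (sets C3), the benzylic cation is captured by the C4 carbonyl oxygen anti to the methyl group (sets C2, trans), and tautomerisation gives the phenol.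

**Step 7**
Reactants: 11 (2S,3S)-6-(benzyloxy)-3-methyl-2-(3,4,5-trimethoxyphenyl)-2,3-dihydro-1-benzofuran-5-ol
Product: 12 (2S,3S)-6-(benzyloxy)-5-methoxy-3-methyl-2-(3,4,5-trimethoxyphenyl)-2,3-dihydro-1-benzofuran
Conditions: MeI (2 equiv), K2CO3, acetone, reflux
Reagents that add atoms: iodomethane, CI
Why: Williamson O-methylation of the only free phenol; the stereocenters are not touched.

**Step 8**
Reactants: 12 (2S,3S)-6-(benzyloxy)-5-methoxy-3-methyl-2-(3,4,5-trimethoxyphenyl)-2,3-dihydro-1-benzofuran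
Product: 14 (2S,3S)-5,5-dimethoxy-3-methyl-2-(3,4,5-trimethoxyphenyl)-2,3-dihydro-1-benzofuran-6(5H)-one, via (2S,3S)-5-methoxy-3-methyl-2-(3,4,5-trimethoxyphenyl)-2,3-dihydro-1-benzofuran-6-ol 13 (not isolated)
Conditions: H2 (1 atm), Pd/C, MeOH, rt; filter under N2; then PhI(OAc)2 (1.1 equiv), 0 °C, 15 min
Reagents that add atoms: methanol, CO
Why: Benzyl ether hydrogenolysis followed by oxidative dearomatisation of the 2-methoxyphenol with a trivalent iodine reagent, methanol adding at the methoxy-bearing ortho carbon to give the ortho-quinone monoketal; C5 carries two methoxy groups, so no new stereocenter arises.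

**Step 9**
Reactants: 14 (2S,3S)-5,5-dimethoxy-3-methyl-2-(3,4,5-trimethoxyphenyl)-2,3-dihydro-1-benzofuran-6(5H)-one
Product: 15 (2S,3S,6S)-5,5-dimethoxy-3-methyl-6-(prop-2-en-1-yl)-2-(3,4,5-trimethoxyphenyl)-2,3,5,6-tetrahydro-1-benzofuran-6-ol
Conditions: allylB(pin) (1.5 equiv), CuF2·2H2O (3 mol %), iPr-DuPHOS (6 mol %, enantiomer as required to set 6S), La(OiPr)3 (4.5 mol %), DMF, −40 °C; pH 7 buffer work-up
Reagents that add atoms: allylboronic acid pinacol ester, C=CCB1OC(C)(C)C(C)(C)O1
Why: Copper-catalysed enantioselective allylboration of a ketone (Shibasaki type), in which the chiral allylcopper adds 1,2 to the C6 carbonyl, distinguishing the bulky ketal flank from the vinyl CH flank and attacking the Re face (anti to the C3 methyl group) to set 6S under catalyst control.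

**Step 10**
Reactants: 15 (2S,3S,6S)-5,5-dimethoxy-3-methyl-6-(prop-2-en-1-yl)-2-(3,4,5-trimethoxyphenyl)-2,3,5,6-tetrahydro-1-benzofuran-6-ol
Product: 17 (2S,3S,5R)-5-methoxy-3-methyl-5-(prop-2-en-1-yl)-2-(3,4,5-trimethoxyphenyl)-2,3-dihydro-1-benzofuran-6(5H)-one, via trimethylsilyl ether 16 (not isolated)
Conditions: TMSOTf (1.3 equiv), 2,6-di-tert-butyl-4-methylpyridine (1.5 equiv), CH2Cl2, −78 → −40 °C; Et3N quench at −78 °C
Reagents that add atoms: trimethylsilyl trifluoromethanesulfonate, C[Si](C)(C)OS(=O)(=O)C(F)(F)F (its silyl group is present in 16 only)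
Why: Proposed new method: TMSOTf silylates O6 and then removes one ketal methoxy group from C5 to give a methoxy-stabilised cyclohexadienyl (oxocarbenium) cation with most of its charge on C5; the C6–allyl bond migrates to C5 on its own face while the O6–Si oxygen turns C6 into the vinylogous-ester carbonyl (pushed by O1) and TMS+ is lost, so 6S is relayed to 5R and the surviving ketal methoxy becomes the C5 ether; the closest known reaction types are the Lewis-acid semipinacol 1,2-shift of α-silyloxy acetals (Tsuchihashi–Suzuki type) and the α-ketol rearrangement of ortho-quinols, neither shown on a masked ortho-benzoquinone carbinol, where re-aromatisation competes.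

**Compound list**
1 | p-cresol (4-methylphenol) | Cc1ccc(O)cc1 | starting material
2 | 2,6-dibromo-4-methylphenol | Cc1cc(Br)c(O)c(Br)c1 | intermediate
3 | 2,6-dibromo-4-(dibromomethyl)phenol | BrC(Br)c1cc(Br)c(O)c(Br)c1 | intermediate
4 | 3,5-dibromo-4-hydroxybenzaldehyde | O=Cc1cc(Br)c(O)c(Br)c1 | intermediate
5 | sodium 4-formyl-2,6-dimethoxyphenoxide (syringaldehyde sodium salt) | COc1cc(C=O)cc(OC)c1[O-].[Na+] | intermediate
6 | 3,4,5-trimethoxybenzaldehyde | COc1cc(C=O)cc(OC)c1OC | intermediate
7 | (E)-1,2,3-trimethoxy-5-(prop-1-en-1-yl)benzene | C/C=C/c1cc(OC)c(OC)c(OC)c1 | intermediate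
8 | resorcinol (benzene-1,3-diol) | Oc1cccc(O)c1 | starting material
9 | 3-(benzyloxy)phenol | Oc1cccc(OCc2ccccc2)c1 | intermediate
10 | 2-(benzyloxy)cyclohexa-2,5-diene-1,4-dione | O=C1C=CC(=O)C(OCc2ccccc2)=C1 | intermediate
11 | (2S,3S)-6-(benzyloxy)-3-methyl-2-(3,4,5-trimethoxyphenyl)-2,3-dihydro-1-benzofuran-5-ol | Oc1cc2c(cc1OCc1ccccc1)O[C@H](c1cc(OC)c(OC)c(OC)c1)[C@H]2C | intermediate
12 | (2S,3S)-6-(benzyloxy)-5-methoxy-3-methyl-2-(3,4,5-trimethoxyphenyl)-2,3-dihydro-1-benzofuran | COc1cc2c(cc1OCc1ccccc1)O[C@H](c1cc(OC)c(OC)c(OC)c1)[C@H]2C | intermediate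
13 | (2S,3S)-5-methoxy-3-methyl-2-(3,4,5-trimethoxyphenyl)-2,3-dihydro-1-benzofuran-6-ol | COc1cc2c(cc1O)O[C@H](c1cc(OC)c(OC)c(OC)c1)[C@H]2C | intermediate
14 | (2S,3S)-5,5-dimethoxy-3-methyl-2-(3,4,5-trimethoxyphenyl)-2,3-dihydro-1-benzofuran-6(5H)-one | COC1(OC)C=C2C(=CC1=O)O[C@H](c1cc(OC)c(OC)c(OC)c1)[C@H]2C | intermediate
15 | (2S,3S,6S)-5,5-dimethoxy-3-methyl-6-(prop-2-en-1-yl)-2-(3,4,5-trimethoxyphenyl)-2,3,5,6-tetrahydro-1-benzofuran-6-ol | COC1(OC)C=C2C(=C[C@@]1(O)CC=C)O[C@H](c1cc(OC)c(OC)c(OC)c1)[C@H]2C | intermediate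
16 | (2S,3S,6S)-5,5-dimethoxy-3-methyl-6-(prop-2-en-1-yl)-2-(3,4,5-trimethoxyphenyl)-6-[(trimethylsilyl)oxy]-2,3,5,6-tetrahydro-1-benzofuran | COC1(OC)C=C2C(=C[C@@]1(O[Si](C)(C)C)CC=C)O[C@H](c1cc(OC)c(OC)c(OC)c1)[C@H]2C | intermediate
17 | (2S,3S,5R)-5-methoxy-3-methyl-5-(prop-2-en-1-yl)-2-(3,4,5-trimethoxyphenyl)-2,3-dihydro-1-benzofuran-6(5H)-one | C=CC[C@@]1(OC)C=C2C(=CC1=O)O[C@H](c1cc(OC)c(OC)c(OC)c1)[C@H]2C | target

**Step count**
Total: 10 steps. Longest linear sequence: 8 steps (1, 2, 3, 6, 7, 8, 9, 10, from p-cresol).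

**Steps most likely to fail**

Step 10 (the proposed semipinacol). The cation could instead move the allyl group to C7, lose it, or pass it to C4 by a [3,3] path; each of these re-aromatises the ring. Acid could also open the benzylic C2–O1 bond. The fallback uses known chemistry, sets out from 15 and comes back at 17. Mild ketal hydrolysis (aqueous oxalic acid, THF, 0 °C) gives the ortho-quinol (2S,3S,6S)-6-hydroxy-3-methyl-6-(prop-2-en-1-yl)-2-(3,4,5-trimethoxyphenyl)-2,3-dihydro-1-benzofuran-5(6H)-one F3. Its α-ketol rearrangement (catalytic Sc(OTf)3, CH2Cl2, 0 °C) moves the allyl group suprafacially to C5, driven by formation of the vinylogous ester, and gives (2S,3S,5R)-5-hydroxy-3-methyl-5-(prop-2-en-1-yl)-2-(3,4,5-trimethoxyphenyl)-2,3-dihydro-1-benzofuran-6(5H)-one F4. O-methylation of this tertiary ketol with MeOTf and 2,6-di-tert-butyl-4-methylpyridine in CH2Cl2 then gives 17.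

Step 9 (catalyst-controlled allylation). The ketone is a hindered vinylogous ester next to a ketal, and the catalyst has to override whatever small bias the remote C2/C3 centers impose; the diastereomer ratio may be poor or the monoketal may dimerise first. The fallback sets out from 14 and comes back at 15. Allylmagnesium bromide in THF at −78 °C adds fast and without facial control, giving 15 together with its C6 epimer (2S,3S,6R)-5,5-dimethoxy-3-methyl-6-(prop-2-en-1-yl)-2-(3,4,5-trimethoxyphenyl)-2,3,5,6-tetrahydro-1-benzofuran-6-ol F2. The two diastereomers are separated on Et3N-deactivated silica and 15 goes on to step 10.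

Step 6 (enantioselective formal [3+2]). Yield and enantiomeric excess with the benzyloxyquinone and the trimethoxy alkene may be moderate, and some [5+2] adduct may form. The fallback sets out from 7 and 10 and comes back at 11. The achiral promoter TiCl4/Ti(OiPr)4 (CH2Cl2, −78 → 0 °C) gives the racemic trans product, that is 11 together with (2R,3R)-6-(benzyloxy)-3-methyl-2-(3,4,5-trimethoxyphenyl)-2,3-dihydro-1-benzofuran-5-ol F1. Preparative chiral-phase SFC (amylose carbamate column) separates the enantiomers and 11 goes on to step 7.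

**Further compounds**
F1 | step 6 | (2R,3R)-6-(benzyloxy)-3-methyl-2-(3,4,5-trimethoxyphenyl)-2,3-dihydro-1-benzofuran-5-ol | Oc1cc2c(cc1OCc1ccccc1)O[C@@H](c1cc(OC)c(OC)c(OC)c1)[C@@H]2C
F2 | step 9 | (2S,3S,6R)-5,5-dimethoxy-3-methyl-6-(prop-2-en-1-yl)-2-(3,4,5-trimethoxyphenyl)-2,3,5,6-tetrahydro-1-benzofuran-6-ol | COC1(OC)C=C2C(=C[C@]1(O)CC=C)O[C@H](c1cc(OC)c(OC)c(OC)c1)[C@H]2C
F3 | step 10 | (2S,3S,6S)-6-hydroxy-3-methyl-6-(prop-2-en-1-yl)-2-(3,4,5-trimethoxyphenyl)-2,3-dihydro-1-benzofuran-5(6H)-one | O=C1C=C2C(=C[C@@]1(O)CC=C)O[C@H](c1cc(OC)c(OC)c(OC)c1)[C@H]2C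
F4 | step 10 | (2S,3S,5R)-5-hydroxy-3-methyl-5-(prop-2-en-1-yl)-2-(3,4,5-trimethoxyphenyl)-2,3-dihydro-1-benzofuran-6(5H)-one | C=CC[C@@]1(O)C=C2C(=CC1=O)O[C@H](c1cc(OC)c(OC)c(OC)c1)[C@H]2C
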